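## Retrosynthetic overview

1. Target 11 ⇒ last bond made is the tertiary C4′–Br, by cobalt-hydride H-atom transfer (radical) hydrobromination of the exo-methylene allylic chloride 10, with Br delivered anti to the axial C3′–Cl.
2. 10 ⇒ ene-type allylic chlorination of the cyclohexene in bromo-oxane 8; chlorination plus radical hydrobromination together give the "Br on the tertiary carbon, Cl on the secondary carbon, trans-diaxial" pattern.
3. Oxane ring ⇒ 6-endo bromoetherification of tertiary alcohol 7 (forms O1–C6 and C5–Br).
4. 7 ⇒ Felkin–Anh MeLi addition to α-silyloxy ketone 6 ⇒ asymmetric enolate hydroxylation and prenylation of ketone 3.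
5. 3 ⇒ catalytic enantioselective Diels–Alder of isoprene and methyl vinyl ketone. Ring order: cyclohexene first, oxane second, ring halogens last.

Assumption: the catalyst and oxaziridine antipodes named are the ones that give the drawn configurations; if the observed sense is opposite, the mirror-image catalyst or reagent is used.

Numbering used below: oxane O1, C2 (quaternary), C3 (carbinol), C5 (CHBr), C6 (CMe2); cyclohexane C1′ (attached to C2), C3′ (Cl), C4′ (Br, Me).

## Route

**Step 1**
Reactants: 1 isoprene; 2 methyl vinyl ketone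
Product: 3 (R)-1-(4-methylcyclohex-3-en-1-yl)ethan-1-one
Conditions: (S)-B-o-tolyl-diphenylprolinol oxazaborolidine·HNTf2 (10 mol%), CH2Cl2, −40 → −20 °C
Reagents that add atoms: none
Why: Cationic oxazaborolidine (Corey) catalysed Diels–Alder reaction; Lewis-acid activation of the enone gives the "para" (1,4) regioisomer and the catalyst shields one enone face to set C1′ (R).

**Step 2**
Reactants: 3; 4 prenyl bromide (1-bromo-3-methylbut-2-ene)
Product: 5 (R)-5-methyl-1-(4-methylcyclohex-3-en-1-yl)hex-4-en-1-one
Conditions: LDA (1.05 equiv), THF, −78 °C; then 4, DMPU, −78 → −20 °C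
Reagents that add atoms: none
Why: Kinetic enolate alkylation; LDA deprotonates the methyl group rather than the ring methine, so C1′ is not epimerised and the reactive primary allylic bromide is displaced by SN2.

**Step 3**
Reactants: 5
Product: 6 (2S)-2-[(tert-butyldimethylsilyl)oxy]-5-methyl-1-[(1R)-4-methylcyclohex-3-en-1-yl]hex-4-en-1-one
Conditions: NaHMDS, THF, −78 °C; (+)-(8,8-dichlorocamphorylsulfonyl)oxaziridine, −78 °C; then TBSOTf, 2,6-lutidine, −78 → 0 °C (one pot)
Reagents that add atoms: (+)-(8,8-dichlorocamphorylsulfonyl)oxaziridine, CC1(C)C2CCC13CS(=O)(=O)N4OC34C2(Cl)Cl (constitution; (+)-enantiomer used; adds O); TBSOTf, CC(C)(C)[Si](C)(C)OS(=O)(=O)C(F)(F)F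
Why: Davis asymmetric enolate hydroxylation; the (Z)-sodium enolate forms on the less hindered CH2 side and the chiral oxaziridine transfers oxygen under reagent control to set the carbinol centre (S) without touching either alkene, and the alkoxide is silylated in situ.

**Step 4**
Reactants: 6
Product: 7 (2S,3S)-3-[(tert-butyldimethylsilyl)oxy]-6-methyl-2-[(1R)-4-methylcyclohex-3-en-1-yl]hept-5-en-2-ol
Conditions: MeLi, CeCl3, THF, −78 °C
Reagents that add atoms: methyllithium, [Li]C
Why: Non-chelating Felkin–Anh 1,2-addition; the bulky OTBS group sits anti to the incoming methyl, which sets the tertiary carbinol (S) syn to the silyloxy group, and the organocerium suppresses enolisation.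

**Step 5**
Reactants: 7
Product: 8 tert-butyl{[(2S,3S,5S)-5-bromo-2,6,6-trimethyl-2-[(1R)-4-methylcyclohex-3-en-1-yl]oxan-3-yl]oxy}dimethylsilane
Conditions: TBCO (1.05 equiv), MeNO2, 0 °C → rt
Reagents that add atoms: 2,4,4,6-tetrabromocyclohexa-2,5-dienone (TBCO), O=C1C(Br)=CC(Br)(Br)C=C1Br
Why: 6-endo bromoetherification; the tertiary OH opens the side-chain bromonium at the Me2C terminus through a chair with the cyclohexenyl group equatorial, the OTBS axial and Br equatorial, which sets C5 (S), while the TBS ether blocks 5-endo closure by the C3 oxygen.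

**Step 6**
Reactants: 8
Product: 9 tert-butyl{[(2S,3S,5S)-5-bromo-2-[(1R,3S)-3-chloro-4-methylidenecyclohexyl]-2,6,6-trimethyloxan-3-yl]oxy}dimethylsilane
Conditions: Ca(OCl)2, CO2 (dry ice), CH2Cl2/H2O, 0 °C
Reagents that add atoms: calcium hypochlorite (HOCl source), [Ca+2].[O-]Cl.[O-]Cl
Why: Ene-type allylic chlorination with HOCl; Cl+ attacks the only remaining alkene at its CH carbon from the axial direction, which places Cl axial and trans to the C1′ substituent (C3′ S), and the tertiary cation loses a methyl proton (any endocyclic alkene isomer gives the same radical in step 8 and need not be separated).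

**Step 7**
Reactants: 9
Product: 10 (2S,3S,5S)-5-bromo-2-[(1R,3S)-3-chloro-4-methylidenecyclohexyl]-2,6,6-trimethyloxan-3-ol
Conditions: HF·pyridine, pyridine, THF, 0 °C → rt
Reagents that add atoms: none
Why: Buffered fluoride desilylation; these conditions cleave the hindered secondary TBS ether without ionising the allylic chloride or eliminating the secondary bromide, and no stereocentre is affected.

**Step 8 (key step)**
Reactants: 10
Product: 11 (2S,3S,5S)-5-bromo-2-[(1R,3S,4S)-4-bromo-3-chloro-4-methylcyclohexyl]-2,6,6-trimethyloxan-3-ol (target)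
Conditions: Co(acac)2, t-BuOOH, Et3SiH, TsBr, n-PrOH, 23 °C
Reagents that add atoms: p-toluenesulfonyl bromide, Cc1ccc(cc1)S(=O)(=O)Br
Why: Mukaiyama-type Markovnikov HAT hydrobromination; Co–H delivers H• to the exocyclic CH2 and the tertiary C4′ radical, whose adjacent axial C–Cl blocks the syn face, abstracts Br from TsBr by axial attack anti to chlorine to set C4′ (S) as the trans-diaxial bromochloride, while Cl• loss or 1,2-Cl shift from the β-chloro radical is slow and uphill.

## Compound list

1 | isoprene (2-methylbuta-1,3-diene) | C=CC(C)=C | starting material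
2 | methyl vinyl ketone (but-3-en-2-one) | CC(=O)C=C | starting material
3 | (R)-1-(4-methylcyclohex-3-en-1-yl)ethan-1-one | CC(=O)[C@@H]1CCC(C)=CC1 | intermediate
4 | prenyl bromide (1-bromo-3-methylbut-2-ene) | CC(C)=CCBr | starting material
5 | (R)-5-methyl-1-(4-methylcyclohex-3-en-1-yl)hex-4-en-1-one | CC(C)=CCCC(=O)[C@@H]1CCC(C)=CC1 | intermediate
6 | (2S)-2-[(tert-butyldimethylsilyl)oxy]-5-methyl-1-[(1R)-4-methylcyclohex-3-en-1-yl]hex-4-en-1-one | CC(C)=CC[C@H](O[Si](C)(C)C(C)(C)C)C(=O)[C@@H]1CCC(C)=CC1 | intermediate
7 | (2S,3S)-3-[(tert-butyldimethylsilyl)oxy]-6-methyl-2-[(1R)-4-methylcyclohex-3-en-1-yl]hept-5-en-2-ol | O[C@@](C)([C@@H]1CCC(C)=CC1)[C@@H](O[Si](C)(C)C(C)(C)C)CC=C(C)C | intermediate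
8 | tert-butyl{[(2S,3S,5S)-5-bromo-2,6,6-trimethyl-2-[(1R)-4-methylcyclohex-3-en-1-yl]oxan-3-yl]oxy}dimethylsilane | CC1(C)O[C@@](C)([C@@H]2CCC(C)=CC2)[C@@H](O[Si](C)(C)C(C)(C)C)C[C@@H]1Br | intermediate
9 | tert-butyl{[(2S,3S,5S)-5-bromo-2-[(1R,3S)-3-chloro-4-methylidenecyclohexyl]-2,6,6-trimethyloxan-3-yl]oxy}dimethylsilane | CC1(C)O[C@@](C)([C@@H]2CCC(=C)[C@@H](Cl)C2)[C@@H](O[Si](C)(C)C(C)(C)C)C[C@@H]1Br | intermediate
10 | (2S,3S,5S)-5-bromo-2-[(1R,3S)-3-chloro-4-methylidenecyclohexyl]-2,6,6-trimethyloxan-3-ol | CC1(C)O[C@@](C)([C@@H]2CCC(=C)[C@@H](Cl)C2)[C@@H](O)C[C@@H]1Br | intermediate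
11 | (2S,3S,5S)-5-bromo-2-[(1R,3S,4S)-4-bromo-3-chloro-4-methylcyclohexyl]-2,6,6-trimethyloxan-3-ol | CC1(C)O[C@@](C)([C@@H]2CC[C@](C)(Br)[C@@H](Cl)C2)[C@@H](O)C[C@@H]1Br | target

## Summary

Total steps: 8. Longest linear sequence: 8 (fully linear from 1 and 2; step 3 is a one-pot hydroxylation/silylation).

Steps most likely to fail, each with a fallback that changes the approach:

- **Step 5 (bromoetherification).** Risks are 5-exo closure, the C5 epimer, and capture of a ring-alkene bromonium by the same tertiary OH to give a bromo-cineole-type bicyclic ether. Fallback: change the order of events. Run the ene-chlorination on ketone 3 and carry the electron-poor exo-methylene allylic chloride through steps 2–4, so that the prenyl alkene is the only nucleophilic alkene when Br+ is introduced; the radical hydrobromination stays last.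
- **Step 6 (ene-chlorination).** The axial/equatorial Cl ratio at C3′ rests only on a kinetic preference for axial attack. Fallback: a stereospecific sequence from 8. NBS/H2O gives the trans-diaxial bromohydrin, base closes it to the epoxide, Et2AlTMP isomerises that to the exocyclic allylic alcohol with an equatorial OH, and PPh3/hexachloroacetone chlorination with SN2 inversion gives the axial chloride 9.
- **Step 8 (HAT hydrobromination).** Risks are reduction or rearrangement of the β-chloro radical, loss of the allylic chloride to low-valent cobalt, and modest facial selectivity. Fallback: reach the same C4′ radical from a different precursor. Open the ring epoxide with chloride at C3′ (trans-diaxial) to the tertiary chlorohydrin, convert the tertiary alcohol to its cesium oxalate, and carry out photoredox deoxygenative bromination with a bromine-atom donor.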